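**Retrosynthetic overview**
1. Ring B hides a γ,δ-unsaturated acid: C1 read as a carboxyl carbon on C7a, the C7a–C7 bond, and a C5=C6 alkene. An oxygen bridge from C1 to C5 turns this into δ-lactone 9, whose ring already contains C7a, C3a and C4.
2. Target 29 ⇐ angelate at C5 (Mitsunobu inversion) and acetate at C1 ⇐ ring A ketol 25 ⇐ acyloin closure C1–C2 of the trans diester 23.
3. 23 ⇐ bridged lactones 14–20. The kinetic cis acid 12 first delivers oxygen to C6, then restricts enolisation of the C5 ketone to C4 for methylenation. C7a is inverted only afterwards (step 12).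
4. 12 ⇐ Ireland–Claisen ring contraction of 9 ⇐ anti vinyl addition to dihydropyranone 6 ⇐ ring-closing metathesis ⇐ asymmetric allylation of enal 1. The C3–C2 arm travels as a vinyl group.
5. Order of rings: temporary δ-lactone (step 3), ring B (step 5), temporary bridging γ-lactone (step 6), ring A (step 14).

Key step: step 5

Locants and faces: target numbering is used for all compounds (C1 OAc, C2 C=O, C3, C3a, C4 =CH2, C5 O-angelate, C6 OH, C7 iPr, C7a). β is the face of the C3a–C3 bond, the C7 isopropyl group, H7a, C6–OH and C1–OAc. α is the face of H3a, the C7a–C1 bond and the C5 angelate.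

Assumption: of the ring A ketols, the 2-oxo-1β-ol is taken as the most stable, as is general for trans-hydrindane ketols. Its hydroxyl is quasi-equatorial and hydrogen-bonded to the ketone, and its carbonyl lies away from the strained trans ring fusion.

Step 1
Reactants: 1 (E)-4-methylpent-2-enal; 2 allyltributylstannane
Product: 3 (4R,5E)-7-methylocta-1,5-dien-4-ol
Conditions: (R)-BINOL (10 mol %), Ti(OiPr)4 (10 mol %), 4 Å MS, CH2Cl2, −20 °C; sat. aq NaHCO3
Reagents that add atoms: none
Why: Keck asymmetric allylation, in which the (R)-BINOL–titanium Lewis acid exposes the Re face of the enal to the stannane, 1,2-addition being the normal course for enals, so the C5 carbinol should be set as R.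

Step 2
Reactants: 3 (4R,5E)-7-methylocta-1,5-dien-4-ol; 4 acryloyl chloride
Product: 5 (4R,5E)-7-methylocta-1,5-dien-4-yl acrylate
Conditions: Et3N, DMAP (cat.), CH2Cl2, 0 °C
Reagents that add atoms: none
Why: Ordinary O-acylation of a secondary allylic alcohol with an acid chloride, which does not touch the stereocentre.

Step 3
Reactants: 5 (4R,5E)-7-methylocta-1,5-dien-4-yl acrylate
Product: 6 (6R)-6-[(E)-3-methylbut-1-enyl]-5,6-dihydro-2H-pyran-2-one
Conditions: RuCl2(=CHPh)(PCy3)2 (first-generation Grubbs catalyst, 5 mol %), CH2Cl2 (5 mM), 40 °C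
Reagents that add atoms: none
Why: Ring-closing metathesis, in which the catalyst loads on the terminal allyl alkene and closes onto the acrylate to the six-membered unsaturated lactone, while the hindered internal E alkene should be left alone by this less active catalyst.

Step 4
Reactants: 6 (6R)-6-[(E)-3-methylbut-1-enyl]-5,6-dihydro-2H-pyran-2-one; 7 vinylmagnesium bromide
Product: 9 (4S,6R)-4-ethenyl-6-[(E)-3-methylbut-1-enyl]oxan-2-one (trans lactone), via trimethylsilyl ketene acetal 8 (not isolated)
Conditions: CuI (10 mol %), LiCl (20 mol %), TMSCl (1.5 equiv), THF, −78 → −40 °C; 1 M HCl work-up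
Reagents that add atoms: none
Why: Copper-catalysed, TMSCl-accelerated conjugate addition, in which vinyl attacks C3a axially on the half-chair, anti to the pseudo-equatorial C5 alkenyl group; this is the known way to trans-4,6-disubstituted valerolactones and at low temperature should outrun allylic substitution at C5–O, so it sets C3a.

Step 5
Reactants: 9 (4S,6R)-4-ethenyl-6-[(E)-3-methylbut-1-enyl]oxan-2-one
Product: 12 (1S,2R,6R)-6-ethenyl-2-(propan-2-yl)cyclohex-3-ene-1-carboxylic acid (C3a vinyl C7a carboxyl C7 isopropyl all β), via silyl ketene acetal 10 (not isolated), via silyl ester 11 (not isolated)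
Conditions: LDA (1.15 equiv), THF, −78 °C; TBSCl (1.3 equiv), DMPU, −78 °C → rt; solvent change, PhMe, 105 °C; 1 M HCl–THF, rt
Reagents that add atoms: none
Why: LDA removes a C7a proton, the only acidic C–H of 9, and O-silylation gives the cyclic ketene acetal 10, which on heating undergoes a concerted [3,3] shift in which C7a bonds to C7 while C5–O breaks, leaving silyl ester 11 that dilute acid hydrolyses to 12. The closest known reaction type is the Ireland–Claisen ring contraction of silyl ketene acetals of 6-alkenyl δ-lactones to cyclohex-3-enecarboxylic acids. Ring B closes as a six-membered carbocycle by sigmatropic contraction of the lactone: because C7a and C5 are also tied by the C3a–C4 bridge, only a boat-like, bicyclo[2.2.2]octane-shaped transition state with an axial alkenyl group is possible, and it can only give the cis C5=C6 alkene inside the ring. C7a is controlled by the C5 stereocentre, since C7 is delivered to the lactone face that carries the alkenyl group, which in the trans lactone is opposite the C3a vinyl group, so that C1 ends cis to the C3a arm. C7 is controlled by the E alkene geometry, which in the boat puts isopropyl in the outer position and hence cis to C1, so 12 should form all-cis with C3a and C7 already as in the target. The step needs O- rather than C-silylation (polar cosolvent, hindered silyl chloride) and no competing pericyclic path, which the substrate secures because the trans lactone can hold the alkenyl group axial with the vinyl group equatorial, the vinyl group is 1,4 to the ketene acetal, and the Cope path open to the 1,5-diene of 12 needs far higher temperature.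

Step 6
Reactants: 12 all-cis vinyl acid
Product: 14 5α-hydroxy-6β,1-lactone (C1(=O)–O–C6 bridge on the β face; C3a vinyl and C7 isopropyl β), via epoxy acid 13 (not isolated)
Conditions: mCPBA (1.05 equiv), CH2Cl2, 0 °C; then CSA (10 mol %), rt
Reagents that add atoms: mCPBA, OOC(=O)c1cccc(Cl)c1
Why: Prilezhaev epoxidation followed by acid-catalysed hydroxylactonisation, in which the peracid should take the more electron-rich ring alkene rather than the vinyl group and come from the α face because the axial C7a carboxyl and the C7 isopropyl cover the β face, and the carboxyl then opens epoxide 13 at C6 in a 5-exo, trans-diaxial (Fürst–Plattner) manner, which sets C6–O β.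

Step 7
Reactants: 14 5α-hydroxy-6β,1-lactone with C3a vinyl
Product: 16 diol lactone (C3a 2-hydroxyethyl; 5α-OH), via bis(9-BBN) adduct 15 (not isolated)
Conditions: 9-BBN (2.5 equiv), THF, 0 °C → rt; then 30 % H2O2, aq NaOAc, 0 °C → rt
Reagents that add atoms: hydrogen peroxide, OO
Why: Brown hydroboration–oxidation, in which the vinyl group is now the only alkene, 9-BBN places boron on terminal C2 without reducing the lactone, and acetate-buffered peroxide avoids lactone hydrolysis.

Step 8
Reactants: 16 diol lactone
Product: 17 5-oxo lactone acid (C3a carboxymethyl)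
Conditions: CrO3, H2SO4, H2O, acetone, 0 °C
Reagents that add atoms: water, O
Why: Jones oxidation takes the primary C2 alcohol to the acid and the axial C5 alcohol to the ketone in one operation, and nothing in 16 is acid-labile.

Step 9
Reactants: 17 5-oxo lactone acid
Product: 18 5-oxo lactone methyl ester (C3a CH2CO2Me)
Conditions: TMSCHN2, PhMe–MeOH, 0 °C
Reagents that add atoms: (trimethylsilyl)diazomethane, C[Si](C)(C)C=[N+]=[N-]
Why: Diazoalkane esterification is neutral and leaves the α-acyloxy ketone untouched.

Step 10
Reactants: 18 5-oxo lactone methyl ester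
Product: 19 4-methylene-5-oxo lactone methyl ester
Conditions: (CH2O)n, iPr2NH·CF3CO2H (1 equiv), CF3CO2H (10 mol %), THF, 65 °C
Reagents that add atoms: paraformaldehyde (as formaldehyde), C=O
Why: Mannich-type α-methylenation (iminium addition to the enol, then loss of the amine), in which C6 and C7a are bridgeheads of the bicyclo[3.2.1] lactone, so by Bredt's rule the C5 ketone can enolise only towards C4 and the lactone not at all, while the ester arm is too weakly acidic to compete.

Step 11
Reactants: 19 4-methylene-5-oxo lactone methyl ester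
Product: 20 4-methylene-5β-hydroxy lactone methyl ester
Conditions: NaBH4, CeCl3·7H2O, MeOH, −78 °C
Reagents that add atoms: none
Why: Luche reduction gives 1,2-addition to the enone, with hydride arriving axially from the α face, anti to the axial C6–O bond, so the equatorial 5β-alcohol should result, ready for inversion in step 17.

Step 12
Reactants: 20 4-methylene-5β-hydroxy lactone methyl ester
Product: 22 trans diester diol (C7a CO2Me α; C3a CH2CO2Me β; C7 iPr β; 5β,6β-diol; C4 methylene), via cis diester 21 (not isolated)
Conditions: NaOMe (0.5 equiv), MeOH, 65 °C; AcOH quench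
Reagents that add atoms: methanol, CO
Why: Methoxide-catalysed transesterification opens the bridged lactone to the axial ester 21, which is now enolisable at C7a, and equilibration moves C1 to the equatorial α position trans to both neighbours, an isomer that cannot relactonise and so drains the equilibrium, which sets C7a as in the target.

Step 13
Reactants: 22 trans diester diol
Product: 23 trans diester 5β,6β-acetonide
Conditions: Me2C(OMe)2, PPTS (cat.), CH2Cl2, rt
Reagents that add atoms: 2,2-dimethoxypropane, COC(C)(C)OC
Why: Acid-catalysed transketalisation protects the cis diol as its isopropylidene acetal.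

Step 14
Reactants: 23 trans diester 5β,6β-acetonide
Product: 25 trans-hydrindane ketol (2-oxo; 1β-OH; 5β,6β-acetonide; C4 methylene), via bis(trimethylsilyl) enediol ether 24 (not isolated)
Conditions: Na (dispersion, 4.5 equiv), TMSCl (6 equiv), PhMe, 110 °C; filter, concentrate; degassed MeOH, K2CO3 (5 mol %), 0 °C
Reagents that add atoms: none
Why: Rühlmann acyloin condensation, in which sodium couples the two ester carbonyls to the five-membered ring A (C1–C2), TMSCl traps the enediolate and methoxide so that C7a is not epimerised, the isolated alkene and the ketal are not reducible under these conditions, and methanolysis should strip the less hindered C2–O silyl group first so that the enol is protonated at C1 and settles as the more stable 2-oxo-1β-ol, which sets C1.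

Step 15
Reactants: 25 trans-hydrindane ketol
Product: 26 1β-acetoxy-2-oxo acetonide
Conditions: Ac2O, pyridine, DMAP (cat.), CH2Cl2, 0 °C
Reagents that add atoms: acetic anhydride, CC(=O)OC(C)=O
Why: DMAP-catalysed acetylation of the only free hydroxyl, kept cold and short so that C1 is not enolised.

Step 16
Reactants: 26 1β-acetoxy-2-oxo acetonide
Product: 27 1β-acetoxy-2-oxo-5β,6β-diol
Conditions: AcOH–H2O (4:1), 40 °C
Reagents that add atoms: none
Why: Mild acid hydrolysis of the ketal, which the acetate, the ketone and the exocyclic alkene should tolerate.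

Step 17
Reactants: 27 1β-acetoxy-2-oxo-5β,6β-diol; 28 angelic acid ((Z)-2-methylbut-2-enoic acid)
Product: 29 target CNP0317011.1
Conditions: PPh3, DIAD, PhMe, 0 °C → rt
Reagents that add atoms: none
Why: Mitsunobu esterification, in which the allylic, equatorial C5–OH is activated in preference to the axial C6–OH wedged against the isopropyl group, angelate displaces it by axial SN2 attack from the α face with inversion to the 5α-ester, and the Z geometry is kept because the acid acts only as a carboxylate nucleophile and is never activated as an acyl donor.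

**Compound list**
1 | (E)-4-methylpent-2-enal | CC(C)/C=C/C=O | starting material
2 | allyltributylstannane | C=CC[Sn](CCCC)(CCCC)CCCC | starting material
3 | (4R,5E)-7-methylocta-1,5-dien-4-ol | C=CC[C@H](/C=C/C(C)C)O | intermediate
4 | acryloyl chloride | C=CC(=O)Cl | starting material
5 | (4R,5E)-7-methylocta-1,5-dien-4-yl acrylate | C=CC[C@H](/C=C/C(C)C)OC(=O)C=C | intermediate
6 | (6R)-6-[(E)-3-methylbut-1-enyl]-5,6-dihydro-2H-pyran-2-one | O=C1C=CC[C@H](/C=C/C(C)C)O1 | intermediate
7 | vinylmagnesium bromide | C=C[Mg]Br | starting material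
8 | trimethylsilyl ketene acetal of 9 | C[Si](C)(C)OC1=C[C@@H](C=C)C[C@H](/C=C/C(C)C)O1 | intermediate
9 | (4S,6R)-4-ethenyl-6-[(E)-3-methylbut-1-enyl]oxan-2-one (trans) | O=C1C[C@@H](C=C)C[C@H](/C=C/C(C)C)O1 | intermediate
10 | tert-butyldimethylsilyl ketene acetal of 9 | CC(C)(C)[Si](C)(C)OC1=C[C@@H](C=C)C[C@H](/C=C/C(C)C)O1 | intermediate
11 | tert-butyldimethylsilyl ester of 12 | C1[C@H](C=C)[C@H](C(=O)O[Si](C)(C)C(C)(C)C)[C@H](C(C)C)C=C1 | intermediate
12 | (1S,2R,6R)-6-ethenyl-2-(propan-2-yl)cyclohex-3-ene-1-carboxylic acid (all-cis) | C1[C@H](C=C)[C@H](C(=O)O)[C@H](C(C)C)C=C1 | intermediate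
13 | 5α,6α-epoxide of 12 | C1[C@H](C=C)[C@H](C(=O)O)[C@H](C(C)C)[C@H]2O[C@@H]12 | intermediate
14 | 5α-hydroxy-6β,1-lactone, C3a vinyl | O=C1O[C@@H]2[C@@H](O)C[C@H](C=C)[C@H]1[C@@H]2C(C)C | intermediate
15 | C2-boryl, C5-O-boryl bis(9-BBN) adduct of 14 | O=C1O[C@@H]2[C@@H](OB3C4CCCC3CCC4)C[C@H](CCB3C4CCCC3CCC4)[C@H]1[C@@H]2C(C)C | intermediate
16 | 5α-hydroxy-6β,1-lactone, C3a 2-hydroxyethyl | O=C1O[C@@H]2[C@@H](O)C[C@H](CCO)[C@H]1[C@@H]2C(C)C | intermediate
17 | 5-oxo-6β,1-lactone, C3a carboxymethyl | O=C1O[C@@H]2C(=O)C[C@H](CC(=O)O)[C@H]1[C@@H]2C(C)C | intermediate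
18 | 5-oxo-6β,1-lactone, C3a CH2CO2Me | O=C1O[C@@H]2C(=O)C[C@H](CC(=O)OC)[C@H]1[C@@H]2C(C)C | intermediate
19 | 4-methylene-5-oxo-6β,1-lactone methyl ester | O=C1O[C@@H]2C(=O)C(=C)[C@H](CC(=O)OC)[C@H]1[C@@H]2C(C)C | intermediate
20 | 4-methylene-5β-hydroxy-6β,1-lactone methyl ester | O=C1O[C@@H]2[C@H](O)C(=C)[C@H](CC(=O)OC)[C@H]1[C@@H]2C(C)C | intermediate
21 | cis diester 5β,6β-diol (C7a CO2Me β) | C=C1[C@H](CC(=O)OC)[C@H](C(=O)OC)[C@H](C(C)C)[C@H](O)[C@@H]1O | intermediate
22 | trans diester 5β,6β-diol (C7a CO2Me α) | C=C1[C@H](CC(=O)OC)[C@@H](C(=O)OC)[C@H](C(C)C)[C@H](O)[C@@H]1O | intermediate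
23 | trans diester 5β,6β-acetonide | C=C1[C@H](CC(=O)OC)[C@@H](C(=O)OC)[C@H](C(C)C)[C@@H]2OC(C)(C)O[C@H]12 | intermediate
24 | 1,2-bis(trimethylsilyloxy)-1-ene of the trans-hydrindane acetonide | C=C1[C@@H]2CC(O[Si](C)(C)C)=C(O[Si](C)(C)C)[C@H]2[C@H](C(C)C)[C@@H]3OC(C)(C)O[C@H]13 | intermediate
25 | 1β-hydroxy-2-oxo trans-hydrindane acetonide | C=C1[C@@H]2CC(=O)[C@H](O)[C@H]2[C@H](C(C)C)[C@@H]3OC(C)(C)O[C@H]13 | intermediate
26 | 1β-acetoxy-2-oxo trans-hydrindane acetonide | C=C1[C@@H]2CC(=O)[C@H](OC(C)=O)[C@H]2[C@H](C(C)C)[C@@H]3OC(C)(C)O[C@H]13 | intermediate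
27 | 1β-acetoxy-2-oxo-5β,6β-diol | C=C1[C@@H]2CC(=O)[C@H](OC(C)=O)[C@H]2[C@H](C(C)C)[C@H](O)[C@@H]1O | intermediate
28 | angelic acid | C/C=C(/C)C(=O)O | starting material
29 | CNP0317011.1 | C=C1[C@@H]2CC(=O)[C@H](OC(C)=O)[C@H]2[C@H](C(C)C)[C@H](O)[C@H]1OC(=O)/C(C)=C\C | target

Total step count: 17. Longest linear sequence: 17 steps (1 → 29).

**Steps most likely to fail**

Step 5. The boat transition state is strained. Ketene acetal 10 may be lost by hydrolysis, C-silylation or thermal decay faster than it rearranges.
- The fallback sets out from 1 and returns at 12. It builds ring B by cycloaddition instead of sigmatropic contraction.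
- Wittig methylenation of 1 with Ph3P=CH2 gives (E)-5-methylhexa-1,3-diene F1.
- A thermal Diels–Alder reaction of F1 with (5S)-5-[(1S,2R,5S)-menthyloxy]furan-2(5H)-one (PhMe, 110 °C) should proceed anti to the menthyloxy group, endo, and with C7 bonding to C7a. This gives the cis-fused menthyloxy lactone F2, all-cis at C3a, C7a and C7.
- Aqueous CF3CO2H removes the auxiliary to give hydroxy lactone F3, the ring form of the C3 aldehyde and C1 acid.
- Excess Ph3P=CH2 methylenates the open aldehyde form to the vinyl acid 12.

Step 14. Electron transfer to the hindered C1 ester may be slow, so that simple ester reduction competes. After desilylation the ketol may drift to the other regioisomer, or lose the C7a configuration through its C1-ketone tautomer.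
- The fallback sets out from 23 and returns at 26. It closes C1–C2 at the aldehyde level and distinguishes the two oxygens by their steric environment.
- LiAlH4 reduces 23 to the diol F4, and Swern oxidation gives the dialdehyde F5.
- SmI2 (THF, −78 °C → rt) effects pinacol cyclisation to the cis 1β,2β-diol F6. The samarium-bridged diolate should form anti to the C7a–C7 bond.
- TBSCl with imidazole silylates the less hindered C2–OH to give silyl ether F7.
- Ac2O with DMAP gives the 1β-acetate F8, and HF·pyridine frees the C2 alcohol F9.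
- Dess–Martin periodinane then gives 26.

Step 17. Angelate may attack the exocyclic methylene carbon with allylic shift, the diol may be tied up as a cyclic phosphorane, or the activated alcohol may eliminate to a diene.
- The fallback sets out from 27 and returns at 29. It inverts C5 by oxidation and directed reduction, then acylates directly.
- MnO2 oxidises only the allylic C5–OH to give the 4-methylene-5-ketone F10.
- Me4NBH(OAc)3 (MeCN–AcOH, −20 °C) binds to the C6β hydroxyl and delivers hydride to the β face of C5, giving the trans-diaxial 5α,6β-diol F11.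
- Angelic acid 28 with 2,4,6-trichlorobenzoyl chloride and Et3N gives the mixed anhydride F12.
- In warm toluene F12 should acylate the less hindered allylic C5–OH of F11 without Z to E isomerisation, giving 29.

**Further compounds**
F1 | step 5 | (E)-5-methylhexa-1,3-diene | C=C/C=C/C(C)C
F2 | step 5 | cis-fused (+)-menthyloxy lactone Diels–Alder adduct | O=C1O[C@H](O[C@H]3C[C@@H](C)CC[C@@H]3C(C)C)[C@H]2CC=C[C@@H](C(C)C)[C@@H]12
F3 | step 5 | hydroxy lactone (ring form of the C3 aldehyde C1 acid) | O=C1OC(O)[C@H]2CC=C[C@@H](C(C)C)[C@@H]12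
F4 | step 14 | C1,C2-diol acetonide | C=C1[C@H](CCO)[C@@H](CO)[C@H](C(C)C)[C@@H]2OC(C)(C)O[C@H]12
F5 | step 14 | C1,C2-dialdehyde acetonide | C=C1[C@H](CC=O)[C@@H](C=O)[C@H](C(C)C)[C@@H]2OC(C)(C)O[C@H]12
F6 | step 14 | 1β,2β-diol trans-hydrindane acetonide | C=C1[C@@H]2C[C@H](O)[C@H](O)[C@H]2[C@H](C(C)C)[C@@H]3OC(C)(C)O[C@H]13
F7 | step 14 | 2β-silyloxy-1β-ol acetonide | C=C1[C@@H]2C[C@H](O[Si](C)(C)C(C)(C)C)[C@H](O)[C@H]2[C@H](C(C)C)[C@@H]3OC(C)(C)O[C@H]13
F8 | step 14 | 1β-acetoxy-2β-silyloxy acetonide | C=C1[C@@H]2C[C@H](O[Si](C)(C)C(C)(C)C)[C@H](OC(C)=O)[C@H]2[C@H](C(C)C)[C@@H]3OC(C)(C)O[C@H]13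
F9 | step 14 | 1β-acetoxy-2β-ol acetonide | C=C1[C@@H]2C[C@H](O)[C@H](OC(C)=O)[C@H]2[C@H](C(C)C)[C@@H]3OC(C)(C)O[C@H]13
F10 | step 17 | 1β-acetoxy-6β-hydroxy-4-methylene-2,5-dione | C=C1[C@@H]2CC(=O)[C@H](OC(C)=O)[C@H]2[C@H](C(C)C)[C@H](O)C1=O
F11 | step 17 | 1β-acetoxy-2-oxo-5α,6β-diol | C=C1[C@@H]2CC(=O)[C@H](OC(C)=O)[C@H]2[C@H](C(C)C)[C@H](O)[C@H]1O
F12 | step 17 | angelic 2,4,6-trichlorobenzoic anhydride | C/C=C(/C)C(=O)OC(=O)c1c(Cl)cc(Cl)cc1Cl
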